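The flavonol is disconnected at two bonds of ring A, C8a–O1 and C4a–C4. These neighbouring carbons, flanked by the C8 diarylethyl arm and by the C5 oxygen, correspond to the two ends of a 3-alkoxyaryne. In a single operation the C4a≡C8a aryne takes up a carboxylate: oxygen ends on C8a and the benzyloxyacetyl carbon on C4a, giving an ortho-hydroxyaryl ketone whose only free phenol later closes ring C without ambiguity. The aryne precursor is a ring A silyl triflate (trimethylsilyl on C4a, triflate on C8a) that already carries the (R)-configured side chain, set beforehand by hydroxyl-directed asymmetric hydrogenation, with all other phenols as benzyl ethers.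

Key step: step 9

Remark: flavone numbering (C4a, C5 to C8, C8a) is used for the ring A carbons at every stage.
Remark: compounds 1, 3, 16 and 20 are taken as catalogue chemicals.
Remark: in step 4 the ligand antipode used is the one that delivers the (R) product; both antipodes are equally available.

Step 1
Reactants: 1 acetosyringone
Product: 2 1-[4-(benzyloxy)-3,5-dimethoxyphenyl]ethanone
Conditions: BnBr, K2CO3, DMF, 60 °C
Reagents that add atoms: benzyl bromide, BrCc1ccccc1
Why: Williamson ether synthesis on the phenoxide should go cleanly with the reactive benzylic bromide despite the two flanking methoxy groups, and the resulting ether is inert to aryllithium and falls only in the final hydrogenolysis.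

Step 2
Reactants: 3 3,5-bis(benzyloxy)phenol
Product: 4 1,3-bis(benzyloxy)-5-(methoxymethoxy)benzene
Conditions: MOMCl, iPr2NEt, CH2Cl2, 0 °C to rt
Reagents that add atoms: chloromethyl methyl ether, COCCl
Why: O-alkylation of the phenol with the chloromethyl ether installs an acetal that survives n-BuLi, is a stronger ortho-director than a benzyl ether and is removed by mild acid.

Step 3
Reactants: 4 1,3-bis(benzyloxy)-5-(methoxymethoxy)benzene; 2 1-[4-(benzyloxy)-3,5-dimethoxyphenyl]ethanone
Product: 7 3,5-bis(benzyloxy)-2-{1-[4-(benzyloxy)-3,5-dimethoxyphenyl]ethenyl}phenol, via aryllithium 5 (not isolated), via tertiary alcohol 6 (not isolated)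
Conditions: n-BuLi, THF, 0 °C; then 2, −78 °C to 0 °C; then 3 M HCl, MeOH/THF, 45 °C; then TsOH·H2O (cat.), toluene, 60 °C
Reagents that add atoms: none
Why: Directed ortho-metalation should place lithium on the carbon between the chelating methoxymethoxy group and a benzyloxy group (the future C8), 1,2-addition to the ketone gives the doubly benzylic carbinol, and acid then cleaves the acetal and drives E1 dehydration to the only possible alkene, since the methyl group alone carries β-hydrogens.

Step 4
Reactants: 7 3,5-bis(benzyloxy)-2-{1-[4-(benzyloxy)-3,5-dimethoxyphenyl]ethenyl}phenol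
Product: 8 3,5-bis(benzyloxy)-2-{(1R)-1-[4-(benzyloxy)-3,5-dimethoxyphenyl]ethyl}phenol
Conditions: [Rh(nbd)2]BF4 (2 mol %), Josiphos ligand 1-[2-(diphenylphosphino)ferrocenyl]ethyldi-tert-butylphosphine (2.2 mol %, enantiomer as required for 8), H2 (10 bar), MeOH/CH2Cl2, 25 °C
Reagents that add atoms: none
Why: In this hydroxyl-directed asymmetric hydrogenation the free phenol ortho to the 1,1-diarylethene binds the cationic rhodium diphosphine complex, so that the chiral ferrocenyl diphosphine decides which alkene face receives hydrogen and sets the (R) methine, while the homogeneous catalyst leaves the benzyl ethers untouched.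

Step 5
Reactants: 8 3,5-bis(benzyloxy)-2-{(1R)-1-[4-(benzyloxy)-3,5-dimethoxyphenyl]ethyl}phenol
Product: 9 3,5-bis(benzyloxy)-2-{(1R)-1-[4-(benzyloxy)-3,5-dimethoxyphenyl]ethyl}phenyl N-isopropylcarbamate
Conditions: iPrNCO, Et3N (cat.), CH2Cl2, rt
Reagents that add atoms: isopropyl isocyanate, CC(C)N=C=O
Why: Base-catalysed addition of the phenol to the isocyanate (carbamoylation) gives the N-monoalkyl carbamate, which directs ortho-metalation strongly and can later be removed under mild base without touching silicon.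

Step 6
Reactants: 9 3,5-bis(benzyloxy)-2-{(1R)-1-[4-(benzyloxy)-3,5-dimethoxyphenyl]ethyl}phenyl N-isopropylcarbamate
Product: 13 3,5-bis(benzyloxy)-2-{(1R)-1-[4-(benzyloxy)-3,5-dimethoxyphenyl]ethyl}-6-(trimethylsilyl)phenyl N-isopropylcarbamate, via N-silyl carbamate 10 (not isolated), via aryllithium 11 (not isolated), via C-silyl N-silyl carbamate 12 (not isolated)
Conditions: TBSOTf, TMEDA, Et2O, 0 °C to rt; then n-BuLi, TMEDA, −78 °C; then TMSCl, −78 °C to rt; aq. NaHSO4 work-up
Reagents that add atoms: chlorotrimethylsilane, C[Si](C)(C)Cl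
Why: After the N–H is masked in the flask as its silyl derivative, directed ortho-metalation should take the only open position ortho to the carbamate (C4a, also activated by the C5 benzyloxy group) at −78 °C, much faster than removal of the hindered diarylmethine hydrogen, which is twisted out of conjugation with ring A, so the stereocenter is kept, and silyl chloride quench followed by hydrolysis of the N–Si bond gives the aryl silane.

Step 7
Reactants: 13 3,5-bis(benzyloxy)-2-{(1R)-1-[4-(benzyloxy)-3,5-dimethoxyphenyl]ethyl}-6-(trimethylsilyl)phenyl N-isopropylcarbamate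
Product: 15 3,5-bis(benzyloxy)-2-{(1R)-1-[4-(benzyloxy)-3,5-dimethoxyphenyl]ethyl}-6-(trimethylsilyl)phenyl trifluoromethanesulfonate, via silyl phenol 14 (not isolated)
Conditions: Et2NH, DBU, MeCN, 40 °C; then PhNTf2, rt
Reagents that add atoms: N-phenylbis(trifluoromethanesulfonimide), O=S(=O)(N(c1ccccc1)S(=O)(=O)C(F)(F)F)C(F)(F)F
Why: Deprotonation of the carbamate N–H triggers E1cB loss of the phenoxide, a process insensitive to the crowding around oxygen, the isocyanate is trapped by diethylamine, and O-triflation of the phenoxide in the same flask avoids handling the acid-sensitive ortho-silyl phenol.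

Step 8
Reactants: 16 benzyloxyacetic acid
Product: 17 caesium benzyloxyacetate
Conditions: CsOH·H2O (1.0 equiv), MeOH, rt; evaporation, toluene azeotrope, 80 °C under vacuum
Reagents that add atoms: caesium hydroxide monohydrate, [Cs+].[OH-].O
Why: Simple acid–base neutralisation followed by rigorous drying should provide the carboxylate as an anhydrous salt free of any proton source.

Step 9
Reactants: 15 3,5-bis(benzyloxy)-2-{(1R)-1-[4-(benzyloxy)-3,5-dimethoxyphenyl]ethyl}-6-(trimethylsilyl)phenyl trifluoromethanesulfonate; 17 caesium benzyloxyacetate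
Product: 19 2-(benzyloxy)-1-[4,6-bis(benzyloxy)-3-{(1R)-1-[4-(benzyloxy)-3,5-dimethoxyphenyl]ethyl}-2-hydroxyphenyl]ethanone, via aryne 18 (not isolated)
Conditions: 17 (3 equiv), CsF (3 equiv), THF (0.02 M), 125 °C, sealed vessel; cold 1 M HCl work-up
Reagents that add atoms: none
Why: Fluoride attacks silicon and triflate leaves from the neighbouring carbon, releasing the C4a≡C8a aryne slowly because CsF is sparingly soluble; the carboxylate oxygen adds to C8a, and the C4a aryl anion, finding no proton, attacks the adjacent ester carbonyl through a four-membered alkoxide that opens to the ketone and the C8a phenoxide, so that the C8a–O1 and C4a–C4 bonds form in one operation. The closest known reaction type is the fluoride-mediated addition of carboxylic acids to arynes with acyl migration, which gives ortho-hydroxyaryl ketones. No ring is closed and no stereocenter is created, and the existing methine is safe because neither fluoride nor carboxylate is basic enough to remove its hydrogen. The step needs regiocontrol on the unsymmetrical aryne: the inductively withdrawing C5 benzyloxy group distorts the triple bond so that the nucleophile attacks the distal carbon C8a and the charge develops at C4a beside oxygen, a bias expected to outweigh the steric shielding of C8a by the C8 side chain. It also needs acyl transfer to beat ester formation and arylation of the product phenoxide, which the anhydrous caesium salt in excess, the high dilution and the slow aryne release are meant to secure.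

Step 10
Reactants: 19 2-(benzyloxy)-1-[4,6-bis(benzyloxy)-3-{(1R)-1-[4-(benzyloxy)-3,5-dimethoxyphenyl]ethyl}-2-hydroxyphenyl]ethanone; 20 4-(benzyloxy)-3-methoxybenzoic acid
Product: 22 2-(benzyloxyacetyl)-3,5-bis(benzyloxy)-6-{(1R)-1-[4-(benzyloxy)-3,5-dimethoxyphenyl]ethyl}phenyl 4-(benzyloxy)-3-methoxybenzoate, via acid chloride 21 (not isolated)
Conditions: 20, (COCl)2, DMF (cat.), CH2Cl2, rt, evaporation; then 19, Et3N, DMAP, CH2Cl2, 0 °C to 40 °C
Reagents that add atoms: none
Why: The acid chloride formed by Vilsmeier-type activation should acylate the single free phenol under nucleophilic catalysis by DMAP, whose acylpyridinium ion is reactive enough to overcome the hydrogen bond to the ketone and the crowding by the C8 side chain.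

Step 11
Reactants: 22 2-(benzyloxyacetyl)-3,5-bis(benzyloxy)-6-{(1R)-1-[4-(benzyloxy)-3,5-dimethoxyphenyl]ethyl}phenyl 4-(benzyloxy)-3-methoxybenzoate
Product: 24 3,5,7-tris(benzyloxy)-2-[4-(benzyloxy)-3-methoxyphenyl]-8-{(1R)-1-[4-(benzyloxy)-3,5-dimethoxyphenyl]ethyl}-4H-chromen-4-one, via 1,3-diketone 23 (not isolated)
Conditions: LiN(SiMe3)2 (2.5 equiv), THF, −78 °C to 0 °C, AcOH quench; then H2SO4 (cat.), AcOH, 50 °C
Reagents that add atoms: none
Why: In this Baker–Venkataraman rearrangement the α-benzyloxy ketone enolate attacks the neighbouring aryl ester and moves the aroyl group from oxygen to carbon, after which mild acid lets the liberated C8a hydroxyl add to the aroyl carbonyl (6-exo-trig) and lose water to give the pyranone, the acyl-deactivated ring A being too electron-poor to ionise the side chain.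

Step 12
Reactants: 24 3,5,7-tris(benzyloxy)-2-[4-(benzyloxy)-3-methoxyphenyl]-8-{(1R)-1-[4-(benzyloxy)-3,5-dimethoxyphenyl]ethyl}-4H-chromen-4-one
Product: 25 3,5,7-trihydroxy-2-(4-hydroxy-3-methoxyphenyl)-8-[(1R)-1-(4-hydroxy-3,5-dimethoxyphenyl)ethyl]-4H-chromen-4-one
Conditions: H2 (1 atm), Pd/C (10% Pd), THF/MeOH, rt
Reagents that add atoms: none
Why: Catalytic hydrogenolysis should cleave all five benzyl ethers under conditions that leave the flavonol enone, the methyl ethers and the diarylmethine stereocenter unchanged.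

Compound list

1 | acetosyringone | CC(=O)c1cc(OC)c(O)c(OC)c1 | starting material
2 | 1-[4-(benzyloxy)-3,5-dimethoxyphenyl]ethanone | CC(=O)c1cc(OC)c(OCc2ccccc2)c(OC)c1 | intermediate
3 | 3,5-bis(benzyloxy)phenol | Oc1cc(OCc2ccccc2)cc(OCc2ccccc2)c1 | starting material
4 | 1,3-bis(benzyloxy)-5-(methoxymethoxy)benzene | COCOc1cc(OCc2ccccc2)cc(OCc2ccccc2)c1 | intermediate
5 | [2,4-bis(benzyloxy)-6-(methoxymethoxy)phenyl]lithium (formed in the flask) | [Li]c1c(OCOC)cc(OCc2ccccc2)cc1OCc1ccccc1 | intermediate
6 | racemic 1-[2,4-bis(benzyloxy)-6-(methoxymethoxy)phenyl]-1-[4-(benzyloxy)-3,5-dimethoxyphenyl]ethanol (formed in the flask) | CC(O)(c1c(OCOC)cc(OCc2ccccc2)cc1OCc1ccccc1)c1cc(OC)c(OCc2ccccc2)c(OC)c1 | intermediate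
7 | 3,5-bis(benzyloxy)-2-{1-[4-(benzyloxy)-3,5-dimethoxyphenyl]ethenyl}phenol | C=C(c1c(O)cc(OCc2ccccc2)cc1OCc1ccccc1)c1cc(OC)c(OCc2ccccc2)c(OC)c1 | intermediate
8 | 3,5-bis(benzyloxy)-2-{(1R)-1-[4-(benzyloxy)-3,5-dimethoxyphenyl]ethyl}phenol | Oc1cc(OCc2ccccc2)cc(OCc2ccccc2)c1[C@H](C)c1cc(OC)c(OCc2ccccc2)c(OC)c1 | intermediate
9 | (R)-aryl N-isopropylcarbamate of 8 | CC(C)NC(=O)Oc1cc(OCc2ccccc2)cc(OCc2ccccc2)c1[C@H](C)c1cc(OC)c(OCc2ccccc2)c(OC)c1 | intermediate
10 | N-(tert-butyldimethylsilyl) derivative of 9 (formed in the flask) | CC(C)N([Si](C)(C)C(C)(C)C)C(=O)Oc1cc(OCc2ccccc2)cc(OCc2ccccc2)c1[C@H](C)c1cc(OC)c(OCc2ccccc2)c(OC)c1 | intermediate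
11 | C4a-lithiated 10 (formed in the flask) | CC(C)N([Si](C)(C)C(C)(C)C)C(=O)Oc1c([Li])c(OCc2ccccc2)cc(OCc2ccccc2)c1[C@H](C)c1cc(OC)c(OCc2ccccc2)c(OC)c1 | intermediate
12 | C4a-trimethylsilyl N-(tert-butyldimethylsilyl) carbamate (formed in the flask) | CC(C)N([Si](C)(C)C(C)(C)C)C(=O)Oc1c([Si](C)(C)C)c(OCc2ccccc2)cc(OCc2ccccc2)c1[C@H](C)c1cc(OC)c(OCc2ccccc2)c(OC)c1 | intermediate
13 | 3,5-bis(benzyloxy)-2-{(1R)-1-[4-(benzyloxy)-3,5-dimethoxyphenyl]ethyl}-6-(trimethylsilyl)phenyl N-isopropylcarbamate | CC(C)NC(=O)Oc1c([Si](C)(C)C)c(OCc2ccccc2)cc(OCc2ccccc2)c1[C@H](C)c1cc(OC)c(OCc2ccccc2)c(OC)c1 | intermediate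
14 | 3,5-bis(benzyloxy)-2-{(1R)-1-[4-(benzyloxy)-3,5-dimethoxyphenyl]ethyl}-6-(trimethylsilyl)phenol (formed in the flask) | Oc1c([Si](C)(C)C)c(OCc2ccccc2)cc(OCc2ccccc2)c1[C@H](C)c1cc(OC)c(OCc2ccccc2)c(OC)c1 | intermediate
15 | ring A silyl triflate with the (R) side chain (TMS at C4a, triflate at C8a) | C[Si](C)(C)c1c(OCc2ccccc2)cc(OCc2ccccc2)c([C@H](C)c2cc(OC)c(OCc3ccccc3)c(OC)c2)c1OS(=O)(=O)C(F)(F)F | intermediate
16 | benzyloxyacetic acid | OC(=O)COCc1ccccc1 | starting material
17 | caesium benzyloxyacetate | [Cs+].[O-]C(=O)COCc1ccccc1 | intermediate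
18 | C4a≡C8a aryne carrying the 5,7-bis(benzyloxy) groups and the (R) side chain at C8 (formed in the flask) | C1(OCc2ccccc2)=CC(OCc2ccccc2)=C([C@H](C)c2cc(OC)c(OCc3ccccc3)c(OC)c2)C#C1 | intermediate
19 | 2-(benzyloxy)-1-[4,6-bis(benzyloxy)-3-{(1R)-1-[4-(benzyloxy)-3,5-dimethoxyphenyl]ethyl}-2-hydroxyphenyl]ethanone | O=C(COCc1ccccc1)c1c(OCc2ccccc2)cc(OCc2ccccc2)c([C@H](C)c2cc(OC)c(OCc3ccccc3)c(OC)c2)c1O | intermediate
20 | 4-(benzyloxy)-3-methoxybenzoic acid | COc1cc(C(=O)O)ccc1OCc1ccccc1 | starting material
21 | 4-(benzyloxy)-3-methoxybenzoyl chloride (formed in the flask) | COc1cc(C(=O)Cl)ccc1OCc1ccccc1 | intermediate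
22 | 2-(benzyloxyacetyl)-3,5-bis(benzyloxy)-6-{(1R)-1-[4-(benzyloxy)-3,5-dimethoxyphenyl]ethyl}phenyl 4-(benzyloxy)-3-methoxybenzoate | O=C(COCc1ccccc1)c1c(OCc2ccccc2)cc(OCc2ccccc2)c([C@H](C)c2cc(OC)c(OCc3ccccc3)c(OC)c2)c1OC(=O)c1ccc(OCc2ccccc2)c(OC)c1 | intermediate
23 | 2-(benzyloxy)-1-[4,6-bis(benzyloxy)-3-{(1R)-1-[4-(benzyloxy)-3,5-dimethoxyphenyl]ethyl}-2-hydroxyphenyl]-3-[4-(benzyloxy)-3-methoxyphenyl]propane-1,3-dione, mixture of epimers at C2 (formed in the flask) | O=C(C(OCc1ccccc1)C(=O)c1ccc(OCc2ccccc2)c(OC)c1)c1c(OCc2ccccc2)cc(OCc2ccccc2)c([C@H](C)c2cc(OC)c(OCc3ccccc3)c(OC)c2)c1O | intermediate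
24 | 3,5,7-tris(benzyloxy)-2-[4-(benzyloxy)-3-methoxyphenyl]-8-{(1R)-1-[4-(benzyloxy)-3,5-dimethoxyphenyl]ethyl}-4H-chromen-4-one | COc1cc(-c2oc3c([C@H](C)c4cc(OC)c(OCc5ccccc5)c(OC)c4)c(OCc4ccccc4)cc(OCc4ccccc4)c3c(=O)c2OCc2ccccc2)ccc1OCc1ccccc1 | intermediate
25 | 3,5,7-trihydroxy-2-(4-hydroxy-3-methoxyphenyl)-8-[(1R)-1-(4-hydroxy-3,5-dimethoxyphenyl)ethyl]-4H-chromen-4-one | COc1cc(-c2oc3c([C@H](C)c4cc(OC)c(O)c(OC)c4)c(O)cc(O)c3c(=O)c2O)ccc1O | target

Total step count: 12. Longest linear sequence: 10 steps (steps 2 to 7 and 9 to 12, from 3); steps 1 and 8 are one-step side branches.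

Steps most likely to fail

Step 9. The carboxylate may add to the crowded aryne with the wrong orientation, the aryl anion may be protonated before acyl transfer (aryl ester instead of ketone), or the product phenoxide may be arylated by a second aryne. The fallback installs the acyl group by directed ortho-metalation instead of aryne chemistry. It sets out from carbamate 9, which is N-silylated and lithiated exactly as in step 6 to give aryllithium 11 (through 10). At −78 °C 11 is quenched with N-methoxy-N-methyl-2-(benzyloxy)acetamide in place of TMSCl, and collapse of the chelated adduct gives the N-silyl ortho-acyl carbamate F1. The same aqueous NaHSO4 work-up hydrolyses its N–Si bond to the ortho-acyl carbamate F2. Et2NH and DBU in MeCN at 40 °C then remove the carbamoyl group by E1cB elimination. The route is rejoined at hydroxy ketone 19, and steps 7 and 8 fall away.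

Step 4. The doubly ortho-substituted ring A is forced out of the alkene plane and may hold the phenol away from rhodium, leading to poor facial discrimination or slow turnover. The fallback obtains the stereocenter by resolution instead of asymmetric catalysis. It sets out from alkene 7, which is hydrogenated with the achiral, hydroxyl-tolerant catalyst [Ir(cod)(PCy3)(py)]PF6 (H2, CH2Cl2, rt, benzyl ethers untouched) to the racemic phenol F3. Preparative chromatography on a polysaccharide-based chiral stationary phase (supercritical CO2/MeOH) then separates the (R)-enantiomer, which is compound 8, from the (S)-enantiomer F4, which is set aside. The route is rejoined at 8.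

Step 6. Under n-BuLi/TMEDA, deprotonation at the benzylic CH2 groups of the benzyl ethers or at the diarylmethine may compete with ring lithiation, the latter eroding configuration. The fallback brings in silicon by halogen–metal exchange and a retro-Brook shift, which needs no long-lived strong base. It sets out from phenol 8: ortho-selective bromination (NBS, iPr2NH cat., CH2Cl2, 0 °C) gives the bromophenol F5, and (Me3Si)2NH in THF at 65 °C gives the trimethylsilyl ether F6. n-BuLi (1.05 equiv) in THF at −78 °C effects bromine–lithium exchange to the aryllithium F7, which undergoes 1,3 O-to-C silyl migration to the lithium salt of silyl phenol 14. PhNTf2 added to the same flask gives the triflate. The route is rejoined at 15, and steps 5 to 7 are replaced.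

Further compounds

F1 | step 9 | N-(tert-butyldimethylsilyl) N-isopropylcarbamate of 19 | CC(C)N([Si](C)(C)C(C)(C)C)C(=O)Oc1c(C(=O)COCc2ccccc2)c(OCc2ccccc2)cc(OCc2ccccc2)c1[C@H](C)c1cc(OC)c(OCc2ccccc2)c(OC)c1
F2 | step 9 | N-isopropylcarbamate of 19 | CC(C)NC(=O)Oc1c(C(=O)COCc2ccccc2)c(OCc2ccccc2)cc(OCc2ccccc2)c1[C@H](C)c1cc(OC)c(OCc2ccccc2)c(OC)c1
F3 | step 4 | racemic 3,5-bis(benzyloxy)-2-{1-[4-(benzyloxy)-3,5-dimethoxyphenyl]ethyl}phenol | Oc1cc(OCc2ccccc2)cc(OCc2ccccc2)c1C(C)c1cc(OC)c(OCc2ccccc2)c(OC)c1
F4 | step 4 | 3,5-bis(benzyloxy)-2-{(1S)-1-[4-(benzyloxy)-3,5-dimethoxyphenyl]ethyl}phenol | Oc1cc(OCc2ccccc2)cc(OCc2ccccc2)c1[C@@H](C)c1cc(OC)c(OCc2ccccc2)c(OC)c1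
F5 | step 6 | 3,5-bis(benzyloxy)-2-bromo-6-{(1R)-1-[4-(benzyloxy)-3,5-dimethoxyphenyl]ethyl}phenol | Oc1c(Br)c(OCc2ccccc2)cc(OCc2ccccc2)c1[C@H](C)c1cc(OC)c(OCc2ccccc2)c(OC)c1
F6 | step 6 | trimethylsilyl ether of F5 | C[Si](C)(C)Oc1c(Br)c(OCc2ccccc2)cc(OCc2ccccc2)c1[C@H](C)c1cc(OC)c(OCc2ccccc2)c(OC)c1
F7 | step 6 | aryllithium from bromine–lithium exchange on F6 | C[Si](C)(C)Oc1c([Li])c(OCc2ccccc2)cc(OCc2ccccc2)c1[C@H](C)c1cc(OC)c(OCc2ccccc2)c(OC)c1
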